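**Retrosynthetic overview**
1. 23 ⇐ 22 ⇐ 21. One hydrogenolysis removes both benzyl ethers and opens the benzylic C–O bond of the epoxide. The epoxide comes from a catalyst-controlled epoxidation of the chromene, which sets the carbinol centre.
2. 21 ⇐ 10 + 19. The quaternary C–CH2 bond is made by asymmetric phase-transfer benzylation of the butenolide ester, which sets the quaternary centre.
3. 10 ⇐ 7 + 8. The butenolide ring is made by phosphine-catalysed C–C cleavage and two-atom ring expansion of an aryl(methoxy)cyclopropenone with methyl glyoxylate (key step).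
4. 7 ⇐ catechol + C3Cl4 (arylation of C3Cl3+, hydrolysis, O-methylation). 19 ⇐ 4-bromophenol + 3-methylbut-2-enal + formaldehyde.
5. Ring order: cyclopropenone → butenolide (fragment 1); pyran ring of the chromene (fragment 2); then oxirane → chromanol last.

Assumption: the facial sense of the ammonium catalyst in step 8 cannot be predicted with certainty. The antipode that gives (2R)-21 is used (both are sold), and the assignment is checked by X-ray or ECD.

**Step 1**
Reactants: 1 catechol (benzene-1,2-diol)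
Product: 2 1,2-bis(benzyloxy)benzene
Conditions: BnBr (2.2 equiv), K2CO3 (2.5 equiv), DMF, 60 °C
Reagents that add atoms: benzyl bromide, BrCc1ccccc1
Why: Williamson ether synthesis on an acidic diphenol, with benzyl chosen because both groups leave in the final hydrogenolysis at no cost in steps.

**Step 2**
Reactants: 2 1,2-bis(benzyloxy)benzene; 3 tetrachlorocyclopropene
Product: 6 2-[3,4-bis(benzyloxy)phenyl]-3-hydroxycycloprop-2-en-1-one, via trichlorocyclopropenium tetrachloroaluminate 4 (not isolated), via aryldichlorocyclopropenium tetrachloroaluminate 5 (not isolated)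
Conditions: 3 + AlCl3 (1.0 equiv each), CH2Cl2, rt, 30 min; 2 (0.9 equiv) added at −78 °C, then to −30 °C; acetone–H2O, 0 °C to rt
Reagents that add atoms: water, O
Why: Friedel–Crafts arylation of the aromatic C3Cl3+ cation para to one OBn group, where the 1:1 salt leaves no free AlCl3 to strip benzyl ethers, the donor aryl group tames cation 5 against a second arylation, and hydrolysis of the two C–Cl bonds gives the known arylhydroxycyclopropenone class.

**Step 3**
Reactants: 6 2-[3,4-bis(benzyloxy)phenyl]-3-hydroxycycloprop-2-en-1-one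
Product: 7 2-[3,4-bis(benzyloxy)phenyl]-3-methoxycycloprop-2-en-1-one
Conditions: TMSCHN2 (1.1 equiv), toluene–MeOH 10:1, 0 °C; used without storage
Reagents that add atoms: (trimethylsilyl)diazomethane, C[Si](C)(C)C=[N+]=[N-]
Why: Diazoalkane O-methylation of a strong vinylogous acid (pKa about 2), whose two oxygens are equivalent by symmetry in the anion, so only one methyl ether can form.

**Step 4**
Reactants: 7 2-[3,4-bis(benzyloxy)phenyl]-3-methoxycycloprop-2-en-1-one; 8 methyl glyoxylate
Product: 10 methyl 3-[3,4-bis(benzyloxy)phenyl]-4-methoxy-5-oxo-2,5-dihydrofuran-2-carboxylate (racemic), via ketenyl phosphonium ylide 9 (not isolated)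
Conditions: MePPh2 (10 mol %), 8 (3 equiv, freshly distilled), toluene, rt, Ar; 7 added over 4 h by syringe pump
Reagents that add atoms: none
Why: Proposed new method: phosphine-catalysed ring expansion (three- to five-membered, insertion of the C=O unit) of an alkoxy(aryl)cyclopropenone, an unsymmetrical donor-substituted class on which this C–C cleavage has not been shown; MePPh2 adds reversibly to either ring alkene carbon, but only the adduct at C(Ar) can break the C(=O)–C(Ar) bond to the benzylic-stabilised ylide 9, whose ylide carbon attacks the very electrophilic, non-enolisable aldehyde 8, after which the alkoxide closes on the ketene carbon and the lactone enolate expels MePPh2, placing Ar next to the new sp3 carbon and OMe next to the lactone carbonyl; slow addition into excess 8 keeps 9 away from the C–H acidic product, which as a carbon acid transfers its proton only slowly; the closest known reaction type is the phosphine-catalysed (3+2) annulation of diaryl and alkyl cyclopropenones with aldehydes; the stereocentre forms racemic and is erased in step 8.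

**Step 5**
Reactants: 11 4-bromophenol; 12 3-methylbut-2-enal
Product: 14 6-bromo-2,2-dimethyl-2H-chromene, via ortho-quinone methide 13 (not isolated)
Conditions: PhB(OH)2 (1 equiv), AcOH, toluene, reflux, Dean–Stark
Reagents that add atoms: none
Why: Chromenylation of a phenol, in which phenylboronic acid templates ortho-selective condensation with the enal and loss of water gives 13, which closes by oxa-6π electrocyclisation.

**Step 6**
Reactants: 14 6-bromo-2,2-dimethyl-2H-chromene; 15 formaldehyde (used as paraformaldehyde)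
Product: 17 (2,2-dimethyl-2H-chromen-6-yl)methanol, via chromenylmagnesium bromide 16 (not isolated)
Conditions: Mg, THF, reflux; (CH2O)n, 0 °C to rt; aq NH4Cl
Reagents that add atoms: none
Why: Grignard formation and addition to formaldehyde (hydroxymethylation), which the chromene tolerates because it has no acidic or electrophilic site.

**Step 7**
Reactants: 17 (2,2-dimethyl-2H-chromen-6-yl)methanol
Product: 19 6-(bromomethyl)-2,2-dimethyl-2H-chromene, via benzylic mesylate 18 (not isolated)
Conditions: MsCl, Et3N, CH2Cl2, −20 °C; then LiBr, THF, 0 °C; solution used at once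
Reagents that add atoms: lithium bromide, [Li+].[Br-]
Why: Mesylation followed by SN2 displacement with bromide (Finkelstein type) keeps the medium basic to neutral, so the acid-labile chromene survives.

**Step 8**
Reactants: 10 methyl 3-[3,4-bis(benzyloxy)phenyl]-4-methoxy-5-oxo-2,5-dihydrofuran-2-carboxylate; 19 6-(bromomethyl)-2,2-dimethyl-2H-chromene
Product: 21 methyl (2R)-3-[3,4-bis(benzyloxy)phenyl]-2-[(2,2-dimethyl-2H-chromen-6-yl)methyl]-4-methoxy-5-oxo-2,5-dihydrofuran-2-carboxylate, via potassium 2-oxidofuran dienolate 20 (not isolated)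
Conditions: Maruoka spiro bis(binaphthyl) ammonium bromide bearing 3,4,5-trifluorophenyl groups (2 mol %), solid K2CO3 (1.5 equiv), toluene, −20 °C, Ar
Reagents that add atoms: none
Why: Asymmetric phase-transfer alkylation, in which K2CO3 deprotonates the doubly activated C2–H to the planar anion 20, whose ion pair with the chiral ammonium cation shields one face so that C-benzylation at the ester-bearing carbon sets the (2R) quaternary centre, as established for the benzo-fused analogues (phthalide-3-carboxylates).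

**Step 9**
Reactants: 21 methyl (2R)-3-[3,4-bis(benzyloxy)phenyl]-2-[(2,2-dimethyl-2H-chromen-6-yl)methyl]-4-methoxy-5-oxo-2,5-dihydrofuran-2-carboxylate
Product: 22 methyl (2R)-3-[3,4-bis(benzyloxy)phenyl]-2-{[(3R,4R)-3,4-epoxy-2,2-dimethylchroman-6-yl]methyl}-4-methoxy-5-oxo-2,5-dihydrofuran-2-carboxylate
Conditions: (R,R)-[N,N'-bis(3,5-di-tert-butylsalicylidene)-1,2-cyclohexanediaminato]MnCl (4 mol %), 4-phenylpyridine N-oxide (20 mol %), aq NaOCl (pH 11.3), CH2Cl2, 0 °C
Reagents that add atoms: sodium hypochlorite, [Na+].[O-]Cl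
Why: Jacobsen–Katsuki epoxidation, for which 2,2-dimethylchromenes are the best substrate class, with the (R,R) complex giving the (3R,4R)-epoxide under catalyst control while the hindered, electron-poor butenolide alkene stays inert.

**Step 10**
Reactants: 22 methyl (2R)-3-[3,4-bis(benzyloxy)phenyl]-2-{[(3R,4R)-3,4-epoxy-2,2-dimethylchroman-6-yl]methyl}-4-methoxy-5-oxo-2,5-dihydrofuran-2-carboxylate
Product: 23 methyl (2R)-3-(3,4-dihydroxyphenyl)-2-{[(3R)-3-hydroxy-2,2-dimethylchroman-6-yl]methyl}-4-methoxy-5-oxo-2,5-dihydrofuran-2-carboxylate (target)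
Conditions: H2 (1 atm), 10% Pd/C, EtOAc, rt
Reagents that add atoms: none
Why: Heterogeneous hydrogenolysis cleaves the two O-benzyl bonds and only the benzylic C4–O bond of the epoxide, so the C3–O bond keeps its (3R) configuration, while the tetrasubstituted alkene and the non-benzylic quaternary C–O bond are inert.

**Compound list**
1 | catechol | Oc1ccccc1O | starting material
2 | 1,2-bis(benzyloxy)benzene | c1ccc(COc2ccccc2OCc2ccccc2)cc1 | intermediate
3 | tetrachlorocyclopropene | ClC1=C(Cl)C1(Cl)Cl | starting material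
4 | trichlorocyclopropenium tetrachloroaluminate | Cl[C+]1C(Cl)=C1Cl.Cl[Al-](Cl)(Cl)Cl | intermediate
5 | [3,4-bis(benzyloxy)phenyl]dichlorocyclopropenium tetrachloroaluminate | Cl[C+]1C(Cl)=C1c1ccc(OCc2ccccc2)c(OCc2ccccc2)c1.Cl[Al-](Cl)(Cl)Cl | intermediate
6 | 2-[3,4-bis(benzyloxy)phenyl]-3-hydroxycycloprop-2-en-1-one | O=C1C(O)=C1c1ccc(OCc2ccccc2)c(OCc2ccccc2)c1 | intermediate
7 | 2-[3,4-bis(benzyloxy)phenyl]-3-methoxycycloprop-2-en-1-one | O=C1C(OC)=C1c1ccc(OCc2ccccc2)c(OCc2ccccc2)c1 | intermediate
8 | methyl glyoxylate | COC(=O)C=O | starting material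
9 | ketenyl phosphonium ylide from 7 and MePPh2 | C[P+](c1ccccc1)(c1ccccc1)[C-](c1ccc(OCc2ccccc2)c(OCc2ccccc2)c1)C(OC)=C=O | intermediate
10 | methyl 3-[3,4-bis(benzyloxy)phenyl]-4-methoxy-5-oxo-2,5-dihydrofuran-2-carboxylate (racemic) | COC(=O)C1OC(=O)C(OC)=C1c1ccc(OCc2ccccc2)c(OCc2ccccc2)c1 | intermediate
11 | 4-bromophenol | Oc1ccc(Br)cc1 | starting material
12 | 3-methylbut-2-enal | CC(C)=CC=O | starting material
13 | 4-bromo-6-(3-methylbut-2-enylidene)cyclohexa-2,4-dien-1-one (ortho-quinone methide) | O=C1C=CC(Br)=CC1=CC=C(C)C | intermediate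
14 | 6-bromo-2,2-dimethyl-2H-chromene | CC1(C)C=Cc2cc(Br)ccc2O1 | intermediate
15 | formaldehyde (as paraformaldehyde) | C=O | starting material
16 | (2,2-dimethyl-2H-chromen-6-yl)magnesium bromide | CC1(C)C=Cc2cc([Mg]Br)ccc2O1 | intermediate
17 | (2,2-dimethyl-2H-chromen-6-yl)methanol | CC1(C)C=Cc2cc(CO)ccc2O1 | intermediate
18 | (2,2-dimethyl-2H-chromen-6-yl)methyl methanesulfonate | CC1(C)C=Cc2cc(COS(C)(=O)=O)ccc2O1 | intermediate
19 | 6-(bromomethyl)-2,2-dimethyl-2H-chromene | CC1(C)C=Cc2cc(CBr)ccc2O1 | intermediate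
20 | potassium 4-[3,4-bis(benzyloxy)phenyl]-3-methoxy-5-(methoxycarbonyl)furan-2-olate | [K+].COC(=O)C1=C(c2ccc(OCc3ccccc3)c(OCc3ccccc3)c2)C(OC)=C([O-])O1 | intermediate
21 | methyl (2R)-3-[3,4-bis(benzyloxy)phenyl]-2-[(2,2-dimethyl-2H-chromen-6-yl)methyl]-4-methoxy-5-oxo-2,5-dihydrofuran-2-carboxylate | COC(=O)[C@]1(Cc2ccc3c(c2)C=CC(C)(C)O3)OC(=O)C(OC)=C1c1ccc(OCc2ccccc2)c(OCc2ccccc2)c1 | intermediate
22 | methyl (2R)-3-[3,4-bis(benzyloxy)phenyl]-2-{[(3R,4R)-3,4-epoxy-2,2-dimethylchroman-6-yl]methyl}-4-methoxy-5-oxo-2,5-dihydrofuran-2-carboxylate | COC(=O)[C@]1(Cc2ccc3c(c2)[C@H]4O[C@H]4C(C)(C)O3)OC(=O)C(OC)=C1c1ccc(OCc2ccccc2)c(OCc2ccccc2)c1 | intermediate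
23 | methyl (2R)-3-(3,4-dihydroxyphenyl)-2-{[(3R)-3-hydroxy-2,2-dimethylchroman-6-yl]methyl}-4-methoxy-5-oxo-2,5-dihydrofuran-2-carboxylate | COC(=O)[C@]1(Cc2ccc3c(c2)C[C@@H](O)C(C)(C)O3)OC(=O)C(OC)=C1c1ccc(O)c(O)c1 | target

**Total step count:** 10. **Longest linear sequence:** 7 (steps 1, 2, 3, 4, 8, 9, 10).

**The three steps most likely to fail**

(a) Step 4, the proposed new step.
- Ring opening from the C(OMe) adduct would give the isomeric tetronate.
- The phosphine could demethylate 7 by SN2 attack at the methyl group.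
- Wittig olefination of 8 could compete with ring closure.
- Ylide 9 could acylate the acidic product.

The fallback uses known chemistry, sets out from 2 and comes back at 10. NBS in MeCN brominates 2 to 4-bromo-1,2-bis(benzyloxy)benzene F1. Mg in THF converts it into [3,4-bis(benzyloxy)phenyl]magnesium bromide F2. Under CuI catalysis F2 opens methyl oxirane-2-carboxylate at its CH2 carbon to give methyl 3-[3,4-bis(benzyloxy)phenyl]-2-hydroxypropanoate F3. Dess–Martin periodinane oxidises F3 to methyl 3-[3,4-bis(benzyloxy)phenyl]-2-oxopropanoate F4. The classical amine-base aldol addition of F4 to excess 8, with spontaneous lactonisation, gives the isotetronic acid methyl 3-[3,4-bis(benzyloxy)phenyl]-4-hydroxy-5-oxo-2,5-dihydrofuran-2-carboxylate F5. O-methylation of F5 with TMSCHN2 gives 10.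

(b) Step 8. The risks are moderate enantioselectivity, O-alkylation or alkylation at the OMe-bearing carbon by the ionisable bromide, and air oxidation of 20. The fallback replaces asymmetric catalysis by resolution, sets out from 10 and 19 and comes back at 21. Alkylation with K2CO3 in DMF without a chiral catalyst gives racemic methyl 3-[3,4-bis(benzyloxy)phenyl]-2-[(2,2-dimethyl-2H-chromen-6-yl)methyl]-4-methoxy-5-oxo-2,5-dihydrofuran-2-carboxylate F6. Preparative supercritical-fluid chromatography on an amylose-type chiral phase then separates 21 from the (2S)-enantiomer of 21 F7, which is discarded.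

(c) Step 2. The risks are loss of benzyl groups, a second arylation of 5 and ring opening during hydrolysis. The fallback builds the three-membered ring by carbene addition instead of arylating a preformed C3 cation, sets out from 2 and comes back at 6.
- NIS with catalytic TFA in MeCN iodinates 2 to 4-iodo-1,2-bis(benzyloxy)benzene F8.
- n-BuLi deprotonates ethoxyacetylene to lithium ethoxyacetylide F9, and ZnCl2 transmetalates it to (ethoxyethynyl)zinc chloride F10.
- Negishi coupling of F10 with F8 under Pd(PPh3)4 gives 1,2-bis(benzyloxy)-4-(ethoxyethynyl)benzene F11.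
- Difluorocarbene (TMSCF3, NaI, THF, 65 °C) adds to F11 to give 1-[3,4-bis(benzyloxy)phenyl]-2-ethoxy-3,3-difluorocyclopropene F12.
- Wet silica gel hydrolyses the CF2 group to 2-[3,4-bis(benzyloxy)phenyl]-3-ethoxycycloprop-2-en-1-one F13.
- Dilute aqueous HCl in THF cleaves the ethyl vinylogous ester to give 6.

**Further compounds**
F1 | step 4 | 4-bromo-1,2-bis(benzyloxy)benzene | Brc1ccc(OCc2ccccc2)c(OCc2ccccc2)c1
F2 | step 4 | [3,4-bis(benzyloxy)phenyl]magnesium bromide | Br[Mg]c1ccc(OCc2ccccc2)c(OCc2ccccc2)c1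
F3 | step 4 | methyl 3-[3,4-bis(benzyloxy)phenyl]-2-hydroxypropanoate (racemic) | COC(=O)C(O)Cc1ccc(OCc2ccccc2)c(OCc2ccccc2)c1
F4 | step 4 | methyl 3-[3,4-bis(benzyloxy)phenyl]-2-oxopropanoate | COC(=O)C(=O)Cc1ccc(OCc2ccccc2)c(OCc2ccccc2)c1
F5 | step 4 | methyl 3-[3,4-bis(benzyloxy)phenyl]-4-hydroxy-5-oxo-2,5-dihydrofuran-2-carboxylate (racemic) | COC(=O)C1OC(=O)C(O)=C1c1ccc(OCc2ccccc2)c(OCc2ccccc2)c1
F6 | step 8 | racemic methyl 3-[3,4-bis(benzyloxy)phenyl]-2-[(2,2-dimethyl-2H-chromen-6-yl)methyl]-4-methoxy-5-oxo-2,5-dihydrofuran-2-carboxylate | COC(=O)C1(Cc2ccc3c(c2)C=CC(C)(C)O3)OC(=O)C(OC)=C1c1ccc(OCc2ccccc2)c(OCc2ccccc2)c1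
F7 | step 8 | (2S)-enantiomer of 21 | COC(=O)[C@@]1(Cc2ccc3c(c2)C=CC(C)(C)O3)OC(=O)C(OC)=C1c1ccc(OCc2ccccc2)c(OCc2ccccc2)c1
F8 | step 2 | 4-iodo-1,2-bis(benzyloxy)benzene | Ic1ccc(OCc2ccccc2)c(OCc2ccccc2)c1
F9 | step 2 | lithium ethoxyacetylide | [Li]C#COCC
F10 | step 2 | (ethoxyethynyl)zinc chloride | Cl[Zn]C#COCC
F11 | step 2 | 1,2-bis(benzyloxy)-4-(ethoxyethynyl)benzene | CCOC#Cc1ccc(OCc2ccccc2)c(OCc2ccccc2)c1
F12 | step 2 | 1-[3,4-bis(benzyloxy)phenyl]-2-ethoxy-3,3-difluorocyclopropene | CCOC1=C(c2ccc(OCc3ccccc3)c(OCc3ccccc3)c2)C1(F)F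
F13 | step 2 | 2-[3,4-bis(benzyloxy)phenyl]-3-ethoxycycloprop-2-en-1-one | CCOC1=C(c2ccc(OCc3ccccc3)c(OCc3ccccc3)c2)C1=O
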